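A direct plan would grow ring A (the phenol ring) on the oxygen of 2,4-dibromophenol A1. O-Alkylation of A1 with a chloromalonate would give the aryloxymalonate A2, and Michael addition to a vinyl ketone, Claisen (Dieckmann-type) closure and decarboxylation would give the 4-aryloxycyclohexane-1,3-dione A3. Bromination to A4, conversion into the dibromoenone A5 and dehydrogenation would then give the phenol.
Its weakest steps would be:
- the construction of ring A on A1 from acyclic pieces (alkylation, Michael addition, Claisen closure, decarboxylation): four linear steps that only assemble a benzene ring that can be bought, with a closure that must compete with retro-Michael cleavage;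
- the change of the 2-bromo-1,3-dione A4 into the vinylogous acyl bromide A5: two enol oxygens compete with only a weak bias, and activation of the wrong one would end in the para-aryloxyphenol isomer;
- the final dehydrogenation of A5 with a quinone at 100 °C under acid: the fully brominated enone would meet the harshest conditions of the plan in its last step.

**Retrosynthetic overview**
- Key disconnection: the ether bond between O and C6 of ring A (phenol ring: C1–OH, C2–Br, C3–Br, C6–OAr). The ortho pair C1–OH/C6–OAr is read as the O=C1–C6=N2 unit of an ortho-quinone diazide, 2,3-dibromo-6-diazocyclohexa-2,4-dien-1-one.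
- Its rhodium carbene inserts into the O–H bond of 2,4-dibromophenol (ring B). This forms O–C6 and restores aromatic ring A with its free C1 hydroxyl in one operation, without a protecting group.
- The diazide comes from 6-amino-2,3-dibromophenol: C2–Br is bought with 2-amino-6-bromophenol, C3–Br is set para to nitrogen on a benzoxazolone.
- No ring of the core is formed; both benzene rings are bought. The benzoxazolone ring is closed and opened only to steer the bromination.
- So there is no ring construction, no choice between two enol oxygens (only the nitrogen-bearing carbon can become the ether carbon), and no oxidation at the end.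

Key step: step 5

Remark: ring A is numbered C1 (OH), C2 and C3 (Br), C6 (aryloxy); ring B carries primed numbers. The target has no stereocentre. 2-Amino-6-bromophenol and 2,4-dibromophenol are taken as commercial.

Step 1
Reactants: 1 2-amino-6-bromophenol
Product: 2 7-bromo-1,3-benzoxazol-2(3H)-one
Conditions: CDI (1.2 equiv), THF, reflux
Reagents that add atoms: 1,1'-carbonyldiimidazole O=C(n1ccnc1)n1ccnc1
Why: Twofold nucleophilic acyl substitution at the carbonyl donor by the amino and the hydroxyl group (cyclic carbamate formation) should close the benzoxazolone, which shields the aminophenol from oxidation and makes the ring nitrogen the directing group for the next step.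

Step 2
Reactants: 2 7-bromo-1,3-benzoxazol-2(3H)-one
Product: 3 6,7-dibromo-1,3-benzoxazol-2(3H)-one
Conditions: Br2 (1.1 equiv), AcOH, 25 to 50 °C
Reagents that add atoms: bromine BrBr
Why: Electrophilic aromatic bromination should enter at C6, para to the ring nitrogen (the stronger donor, as in the parent benzoxazolone) and ortho to the bromine already present, which places the second bromine on the future C3 of ring A, and the two bromines then deactivate the ring against a third substitution.

Step 3
Reactants: 3 6,7-dibromo-1,3-benzoxazol-2(3H)-one
Product: 4 6-amino-2,3-dibromophenol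
Conditions: 10 % aq. NaOH (6 equiv), 100 °C, N2; then HCl to pH 6–7
Reagents that add atoms: none
Why: Saponification of the cyclic carbamate by hydroxide and loss of carbon dioxide from the carbamic acid on neutralisation should free the ortho-aminophenol, while the unactivated aryl bromides are inert to aqueous base.

Step 4
Reactants: 4 6-amino-2,3-dibromophenol
Product: 6 2,3-dibromo-6-diazocyclohexa-2,4-dien-1-one, via diazonium chloride 5 (not isolated)
Conditions: NaNO2 (1.05 equiv), 2 M aq. HCl, 0 °C; then NaHCO3 to pH 7, extraction into ClCH2CH2Cl, dried solution kept cold and dark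
Reagents that add atoms: sodium nitrite [Na+].[O-]N=O
Why: Diazotisation of the primary arylamine gives the ortho-hydroxydiazonium salt, whose acidic phenol is deprotonated on neutralisation to the neutral ortho-quinone diazide, which is not dried down but used at once as a solution.

Step 5
Reactants: 6 2,3-dibromo-6-diazocyclohexa-2,4-dien-1-one; 7 2,4-dibromophenol
Product: 8 2,3-dibromo-6-(2,4-dibromophenoxy)phenol
Conditions: Rh2(OAc)4 (2 mol %), 7 (3 equiv), 4 Å MS, ClCH2CH2Cl, 60 °C, dark, slow addition of 6
Reagents that add atoms: none
Why: Dirhodium tetraacetate should take up the diazo carbon C6 of 6 with loss of N2 to give an electrophilic rhodium-bound quinoid carbene; the oxygen of 7 attacks C6 to form an oxonium ylide, and proton transfer to the C1 oxygen with release of the catalyst gives the aromatic phenol 8 directly, so the O–C6 ether bond and the free C1 hydroxyl arise in one operation. The closest known reaction type is the rhodium-catalysed O–H insertion of ortho-quinone diazides (diazonaphthoquinones) into alcohols and carboxylic acids by quinoid carbene transfer, applied here to a phenol as the O–H partner and helped by the rearomatisation of ring A. No ring is closed and no stereocentre is formed. The step needs chemoselectivity for O–H insertion over thermal or photochemical Wolff ring contraction of 6 and over C-arylation of the phenol: catalysis at 60 °C in the dark with slow addition keeps the diazide concentration low, and the bromine atoms at C2' and C4' of 7 block and deactivate its para and one ortho carbon, which leaves oxygen as the nucleophilic site. Regiochemistry is not at stake, since the ether can only form at the former diazo carbon C6 and the hydroxyl only at the former carbonyl carbon C1. The excess of 7 and the molecular sieves should suppress insertion into the hydroxyl of the product and into water.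

**Compound list**
1 | 2-amino-6-bromophenol | Nc1cccc(Br)c1O | starting material
2 | 7-bromo-1,3-benzoxazol-2(3H)-one | O=C1Nc2cccc(Br)c2O1 | intermediate
3 | 6,7-dibromo-1,3-benzoxazol-2(3H)-one | O=C1Nc2ccc(Br)c(Br)c2O1 | intermediate
4 | 6-amino-2,3-dibromophenol | Nc1ccc(Br)c(Br)c1O | intermediate
5 | 3,4-dibromo-2-hydroxybenzenediazonium chloride (not isolated) | N#[N+]c1ccc(Br)c(Br)c1O.[Cl-] | intermediate
6 | 2,3-dibromo-6-diazocyclohexa-2,4-dien-1-one (ortho-quinone diazide) | O=C1C(Br)=C(Br)C=CC1=[N+]=[N-] | intermediate
7 | 2,4-dibromophenol | Oc1ccc(Br)cc1Br | starting material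
8 | 2,3-dibromo-6-(2,4-dibromophenoxy)phenol | Oc1c(Oc2ccc(Br)cc2Br)ccc(Br)c1Br | target

Total step count: 5. Longest linear sequence: 5 steps (1 → 2 → 3 → 4 → 6 → 8).

**Steps most likely to fail**

1. Step 5. The diazide may be lost by Wolff ring contraction, or the carbene may attack a ring carbon of the phenol or the hydroxyl of the product instead of the O–H bond of 7. The fallback sets out from 7 and comes back at 8. SNAr of the phenoxide of 7 on commercial 2,3-dibromo-6-fluorobenzaldehyde F1 (K2CO3, DMF, 90 °C; the fluoride ortho to the formyl group is displaced) would give 2,3-dibromo-6-(2,4-dibromophenoxy)benzaldehyde F2. Baeyer–Villiger oxidation (mCPBA, CH2Cl2) would give 2,3-dibromo-6-(2,4-dibromophenoxy)phenyl formate F3, and methanolysis (K2CO3, MeOH) would give 8.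

2. Step 4. The light- and heat-sensitive quinone diazide may decompose or undergo azo coupling during neutralisation and extraction. The fallback sets out from 4 and comes back at 8. The diazonium chloride 5, kept in acid, would be treated with KI to give 2,3-dibromo-6-iodophenol F4 (Sandmeyer-type iodination). MOMCl and iPr2NEt would give 1,2-dibromo-4-iodo-3-(methoxymethoxy)benzene F5. Ullmann coupling with 7 at the carbon–iodine bond (CuI, N,N-dimethylglycine, Cs2CO3, dioxane, 90 °C) would give 1,2-dibromo-4-(2,4-dibromophenoxy)-3-(methoxymethoxy)benzene F6, and HCl in MeOH would give 8.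

3. Step 2. Bromine may attack C4 (ortho to nitrogen, para to the first bromine) or substitute twice instead of once at C6. The fallback sets out from 2 and comes back at 3. Nitration (HNO3, H2SO4, 0 °C), which stops after one substitution, would give 7-bromo-6-nitro-1,3-benzoxazol-2(3H)-one F7, purified by crystallisation. Reduction (Fe, NH4Cl, EtOH/H2O, 70 °C) would give 6-amino-7-bromo-1,3-benzoxazol-2(3H)-one F8. Diazotisation (NaNO2, aq. HBr, 0 °C) to 7-bromo-2-oxo-2,3-dihydro-1,3-benzoxazole-6-diazonium bromide F9 and Sandmeyer reaction (CuBr, 60 °C) would give 3.

**Further compounds**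
F1 | step 5 | 2,3-dibromo-6-fluorobenzaldehyde | O=Cc1c(F)ccc(Br)c1Br
F2 | step 5 | 2,3-dibromo-6-(2,4-dibromophenoxy)benzaldehyde | O=Cc1c(Oc2ccc(Br)cc2Br)ccc(Br)c1Br
F3 | step 5 | 2,3-dibromo-6-(2,4-dibromophenoxy)phenyl formate | O=COc1c(Oc2ccc(Br)cc2Br)ccc(Br)c1Br
F4 | step 4 | 2,3-dibromo-6-iodophenol | Oc1c(I)ccc(Br)c1Br
F5 | step 4 | 1,2-dibromo-4-iodo-3-(methoxymethoxy)benzene | COCOc1c(I)ccc(Br)c1Br
F6 | step 4 | 1,2-dibromo-4-(2,4-dibromophenoxy)-3-(methoxymethoxy)benzene | COCOc1c(Oc2ccc(Br)cc2Br)ccc(Br)c1Br
F7 | step 2 | 7-bromo-6-nitro-1,3-benzoxazol-2(3H)-one | O=C1Nc2ccc([N+](=O)[O-])c(Br)c2O1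
F8 | step 2 | 6-amino-7-bromo-1,3-benzoxazol-2(3H)-one | Nc1ccc2NC(=O)Oc2c1Br
F9 | step 2 | 7-bromo-2-oxo-2,3-dihydro-1,3-benzoxazole-6-diazonium bromide | N#[N+]c1ccc2NC(=O)Oc2c1Br.[Br-]
A1 | direct plan | 2,4-dibromophenol | Oc1ccc(Br)cc1Br
A2 | direct plan | dimethyl 2-(2,4-dibromophenoxy)malonate | COC(=O)C(Oc1ccc(Br)cc1Br)C(=O)OC
A3 | direct plan | rac-4-(2,4-dibromophenoxy)cyclohexane-1,3-dione | O=C1CCC(Oc2ccc(Br)cc2Br)C(=O)C1
A4 | direct plan | rac-2-bromo-4-(2,4-dibromophenoxy)cyclohexane-1,3-dione | O=C1CCC(Oc2ccc(Br)cc2Br)C(=O)C1Br
A5 | direct plan | rac-2,3-dibromo-6-(2,4-dibromophenoxy)cyclohex-2-en-1-one | O=C1C(Br)=C(Br)CCC1Oc1ccc(Br)cc1Br
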